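Ring A is disconnected into a vinylketene and an alkynyl ether. A photochemical Danheiser benzannulation joins the L-leucine-derived diazo enone (side-chain oxygen as a silyl ether) with a ring B aryloxypropargyl silyl ether and forges C1–C2, C2–C3 and C5–C6 in one operation. It exploits the pattern of ring A: the C2 oxygen sits between the carbon substituents at C1 and C3, C6 bears the aryloxy group and C4 and C5 bear hydrogen, exactly what a ketene carbonyl, an oxygen-polarised alkyne and the enone-derived diene deliver. The stereocentre comes from the amino acid; O-methylation, deprotection, olefination, oxidation, acetylation and phenol deprotection finish the synthesis.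

Key step: step 14

Remarks on the chemistry:
- Numbering: ring A runs from the carboxyl carbon C1 through C2 (OMe) and C3 (side chain) to C6 (aryloxy); ring B has the ether oxygen at C1', OH at C2', CH3 at C4' and the butenone at C6'.
- The side-chain oxygen travels as a TBS ether and is acetylated late, because an acetate on a benzylic carbon ortho to the phenol freed in step 14 could be expelled (ortho-quinone methide) and would not survive the enolate chemistry of step 6.
- The ring B phenol is a PMB ether, removed oxidatively, because hydrogenolysis or strong acid at the end would endanger the benzylic acetate and the enone.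
- The diazo enone is made by diazo transfer, since enoyl chlorides and diazomethane also react at the C=C bond (pyrazolines).
- The (S) descriptor holds for every compound of the leucine series: O > sp2 carbon > CH2 > H throughout, and no bond to the stereocentre is broken after step 1.
- TBS = tert-butyldimethylsilyl, PMB = 4-methoxybenzyl. The acetonyl ylide, 4-acetamidobenzenesulfonyl azide and CF3CO2CH2CF3 are assumed to be purchased.

Step 1
Reactants: 1 L-leucine
Product: 2 (S)-2-hydroxy-4-methylpentanoic acid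
Conditions: NaNO2, 1 M H2SO4 (aq), 0 °C → rt
Reagents that add atoms: water, O
Why: Nitrous acid deamination (diazotisation–hydrolysis) of the α-amino acid should proceed with net retention through carboxylate participation (two inversions), so the (S) configuration is kept.

Step 2
Reactants: 2 (S)-2-hydroxy-4-methylpentanoic acid
Product: 3 methyl (S)-2-hydroxy-4-methylpentanoate
Conditions: MeOH, H2SO4 (cat.), reflux
Reagents that add atoms: methanol, CO
Why: Fischer esterification in excess methanol does not touch the stereocentre.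

Step 3
Reactants: 3 methyl (S)-2-hydroxy-4-methylpentanoate
Product: 4 methyl (S)-2-[(tert-butyldimethylsilyl)oxy]-4-methylpentanoate
Conditions: TBSCl, imidazole, DMF, rt
Reagents that add atoms: tert-butyldimethylsilyl chloride, CC(C)(C)[Si](C)(C)Cl
Why: Imidazole-promoted O-silylation gives an ether that survives amide base, light, heat and phenoxide chemistry and cannot act as a leaving group.

Step 4
Reactants: 4 methyl (S)-2-[(tert-butyldimethylsilyl)oxy]-4-methylpentanoate
Product: 5 (S)-2-[(tert-butyldimethylsilyl)oxy]-4-methylpentanal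
Conditions: i-Bu2AlH (1.05 equiv), CH2Cl2, −78 °C; MeOH, aq. KNaC4H4O6
Reagents that add atoms: none
Why: Partial ester reduction at −78 °C should stop at the aluminium hemiacetal, which releases the α-silyloxy aldehyde on work-up; the aldehyde is used at once to avoid epimerisation.

Step 5
Reactants: 5 (S)-2-[(tert-butyldimethylsilyl)oxy]-4-methylpentanal
Product: 6 (3E,5S)-5-[(tert-butyldimethylsilyl)oxy]-7-methyloct-3-en-2-one
Conditions: Ph3P=CHC(O)CH3, CH2Cl2, rt → 40 °C
Reagents that add atoms: 1-(triphenylphosphoranylidene)propan-2-one, CC(=O)C=P(c1ccccc1)(c1ccccc1)c1ccccc1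
Why: Wittig olefination with the stabilised acetonyl ylide should give the (E)-enone under neutral conditions that do not epimerise the aldehyde.

Step 6
Reactants: 6 (3E,5S)-5-[(tert-butyldimethylsilyl)oxy]-7-methyloct-3-en-2-one
Product: 8 (3E,5S)-5-[(tert-butyldimethylsilyl)oxy]-1-diazo-7-methyloct-3-en-2-one, via trifluoroacetyl diketone 7 (not isolated)
Conditions: LiN(SiMe3)2, THF, −78 °C; CF3CO2CH2CF3; 5% aq. HCl wash; crude 7, 4-AcNHC6H4SO2N3, Et3N, H2O (1 equiv), MeCN, rt
Reagents that add atoms: 4-acetamidobenzenesulfonyl azide, CC(=O)Nc1ccc(cc1)S(=O)(=O)N=[N+]=[N-]; 2,2,2-trifluoroethyl trifluoroacetate, O=C(OCC(F)(F)F)C(F)(F)F (its CF3CO group is carried only by 7)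
Why: Detrifluoroacetylative diazo transfer (Regitz-type transfer to an activated ketone) — kinetic enolisation at the methyl group, Claisen-type trifluoroacetylation, then N2 transfer with loss of the trifluoroacetyl group — is the standard entry to α'-diazo enones and leaves the γ-stereocentre alone.

Step 7
Reactants: 9 2-methoxy-4-methylphenol
Product: 10 2-hydroxy-3-methoxy-5-methylbenzaldehyde
Conditions: MgCl2, Et3N, (CH2O)n, MeCN, reflux; 1 M HCl
Reagents that add atoms: paraformaldehyde (formaldehyde), C=O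
Why: Magnesium phenoxide-directed ortho-formylation (Casnati–Skattebøl) can occur only at C6, the single free ortho position.

Step 8
Reactants: 10 2-hydroxy-3-methoxy-5-methylbenzaldehyde
Product: 11 2,3-dihydroxy-5-methylbenzaldehyde
Conditions: BBr3, CH2Cl2, −78 → 0 °C; H2O
Reagents that add atoms: none
Why: Lewis acid-mediated aryl methyl ether cleavage unmasks the catechol so that the ring B oxygen can carry a removable group instead of methyl.

Step 9
Reactants: 11 2,3-dihydroxy-5-methylbenzaldehyde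
Product: 12 2-hydroxy-3-[(4-methoxybenzyl)oxy]-5-methylbenzaldehyde
Conditions: NaH (2.2 equiv), DMSO, 20 °C; PMBCl (1.0 equiv); 1 M HCl
Reagents that add atoms: 4-methoxybenzyl chloride, COc1ccc(CCl)cc1
Why: Williamson alkylation of the dianion should occur at O3, because the O2 phenoxide is delocalised into and chelated by the ortho-formyl group and is the weaker nucleophile.

Step 10
Reactants: 12 2-hydroxy-3-[(4-methoxybenzyl)oxy]-5-methylbenzaldehyde
Product: 13 2-(1,3-dioxolan-2-yl)-6-[(4-methoxybenzyl)oxy]-4-methylphenol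
Conditions: HOCH2CH2OH, PPTS (cat.), PhH, reflux (Dean–Stark)
Reagents that add atoms: ethane-1,2-diol, OCCO
Why: Acid-catalysed acetalisation with azeotropic removal of water masks the aldehyde against n-BuLi, and PPTS is mild enough for the PMB ether.

Step 11
Reactants: 13 2-(1,3-dioxolan-2-yl)-6-[(4-methoxybenzyl)oxy]-4-methylphenol; 14 trichloroethene
Product: 15 2-{2-[(E)-1,2-dichloroethenoxy]-3-[(4-methoxybenzyl)oxy]-5-methylphenyl}-1,3-dioxolane
Conditions: K2CO3, DMF, 70 °C
Reagents that add atoms: none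
Why: Base-mediated dichlorovinyl ether synthesis — anti addition of the phenoxide to dichloroacetylene formed transiently from 14 — tolerates di-ortho-substituted phenols and should give the (E)-ether.

Step 12
Reactants: 15 2-{2-[(E)-1,2-dichloroethenoxy]-3-[(4-methoxybenzyl)oxy]-5-methylphenyl}-1,3-dioxolane
Product: 17 3-{2-(1,3-dioxolan-2-yl)-6-[(4-methoxybenzyl)oxy]-4-methylphenoxy}prop-2-yn-1-ol, via lithium acetylide 16 (not isolated)
Conditions: n-BuLi (2.4 equiv), THF, −78 → −40 °C; (CH2O)n, −78 °C → rt; aq. NH4Cl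
Reagents that add atoms: paraformaldehyde (formaldehyde), C=O; n-butyllithium, [Li]CCCC (lithium of 16 only)
Why: Dehydrochlorination followed by chlorine–lithium exchange gives the lithium aryloxyacetylide, whose 1,2-addition to formaldehyde installs the future carboxyl carbon (alkynyl ether synthesis by elimination and halogen–metal exchange).

Step 13
Reactants: 17 3-{2-(1,3-dioxolan-2-yl)-6-[(4-methoxybenzyl)oxy]-4-methylphenoxy}prop-2-yn-1-ol
Product: 18 tert-butyl[(3-{2-(1,3-dioxolan-2-yl)-6-[(4-methoxybenzyl)oxy]-4-methylphenoxy}prop-2-yn-1-yl)oxy]dimethylsilane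
Conditions: TBSCl, imidazole, CH2Cl2, 0 °C → rt
Reagents that add atoms: tert-butyldimethylsilyl chloride, CC(C)(C)[Si](C)(C)Cl
Why: Imidazole-buffered O-silylation of the primary propargylic alcohol keeps the acid-sensitive alkynyl ether away from protic conditions.

Step 14
Reactants: 8 (3E,5S)-5-[(tert-butyldimethylsilyl)oxy]-1-diazo-7-methyloct-3-en-2-one; 18 tert-butyl[(3-{2-(1,3-dioxolan-2-yl)-6-[(4-methoxybenzyl)oxy]-4-methylphenoxy}prop-2-yn-1-yl)oxy]dimethylsilane
Product: 23 6-[(1S)-1-[(tert-butyldimethylsilyl)oxy]-3-methylbutyl]-2-{[(tert-butyldimethylsilyl)oxy]methyl}-3-{2-(1,3-dioxolan-2-yl)-6-[(4-methoxybenzyl)oxy]-4-methylphenoxy}phenol, via vinylketene 19 (not isolated), via vinylcyclobutenone 20 (not isolated), via dienylketene 21 (not isolated), via cyclohexadienone 22 (not isolated)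
Conditions: 8 (1.3 equiv), hν (450 W medium-pressure Hg lamp, Pyrex filter), CH2Cl2, 20 °C; then PhMe, 80 °C
Reagents that add atoms: none
Why: Irradiation expels N2 from 8 and the alkenyl group shifts (Wolff rearrangement) to give vinylketene 19, whose carbonyl carbon is attacked by the oxygen-remote alkyne carbon of 18 in a [2+2] cycloaddition to 4-vinylcyclobutenone 20. Light or heat opens 20 in a reversible 4π-electrocyclic reaction to dienylketene 21, and ring A closes by thermal disrotatory 6π-electrocyclisation between the ketene carbon and the diene terminus (the C2–C3 bond) to dienone 22, which tautomerises to phenol 23. The closest known reaction type is the photochemical Danheiser benzannulation of α-diazo enones with alkoxy- and siloxyalkynes; an aryloxyalkyne is a less electron-rich member of the same alkynyl ether class. No stereocentre is created, since the ring carbons that are sp3 in 20 and 22 become aromatic and the (S)-carbinol carbon is a spectator throughout. The step needs one regiochemistry in the [2+2] event, and the lone pair of the aryloxy oxygen secures it by making the CH2OTBS-bearing carbon the nucleophilic terminus, so that the ketene carbonyl ends as C2 between C1 and C3. The TBS ether on the side chain keeps the new ortho-phenol from expelling a benzylic leaving group and allows any aryl ester formed by ketene acylation of 23 to be cleaved with K2CO3 in MeOH.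

Step 15
Reactants: 23 the phenol from step 14
Product: 24 2-{2-[2-{[(tert-butyldimethylsilyl)oxy]methyl}-4-[(1S)-1-[(tert-butyldimethylsilyl)oxy]-3-methylbutyl]-3-methoxyphenoxy]-3-[(4-methoxybenzyl)oxy]-5-methylphenyl}-1,3-dioxolane
Conditions: MeI, K2CO3, DMF, rt
Reagents that add atoms: iodomethane, CI
Why: Williamson O-methylation of the hindered phenol should be clean because the neighbouring silyl ethers stay on the more basic benzylic oxygens and are not leaving groups.

Step 16
Reactants: 24 the methyl ether from step 15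
Product: 25 2-{2-(hydroxymethyl)-4-[(1S)-1-hydroxy-3-methylbutyl]-3-methoxyphenoxy}-3-[(4-methoxybenzyl)oxy]-5-methylbenzaldehyde
Conditions: HF (48% aq), MeCN, 0 °C → rt
Reagents that add atoms: water, O
Why: Fluoride-assisted desilylation removes both TBS ethers and the same weakly acidic aqueous medium hydrolyses the aryl dioxolane (acetal hydrolysis), while the PMB ether, the diaryl ether and the benzylic carbinol configuration should be unaffected.

Step 17
Reactants: 25 the diol aldehyde from step 16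
Product: 26 (3E)-4-{2-[2-(hydroxymethyl)-4-[(1S)-1-hydroxy-3-methylbutyl]-3-methoxyphenoxy]-3-[(4-methoxybenzyl)oxy]-5-methylphenyl}but-3-en-2-one
Conditions: Ph3P=CHC(O)CH3, PhMe, 80 °C
Reagents that add atoms: 1-(triphenylphosphoranylidene)propan-2-one, CC(=O)C=P(c1ccccc1)(c1ccccc1)c1ccccc1
Why: Wittig olefination with the stabilised ylide gives the (E)-enone and tolerates free alcohols; it is placed before the oxidation of ring A so that only one aldehyde is present.

Step 18
Reactants: 26 the enone diol from step 17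
Product: 27 3-[(1S)-1-hydroxy-3-methylbutyl]-2-methoxy-6-{2-[(4-methoxybenzyl)oxy]-4-methyl-6-[(1E)-3-oxobut-1-en-1-yl]phenoxy}benzaldehyde
Conditions: TEMPO (cat.), PhI(OAc)2 (1.1 equiv), CH2Cl2, rt
Reagents that add atoms: none
Why: Oxoammonium-mediated alcohol oxidation (TEMPO with PhI(OAc)2) should take the primary benzylic alcohol much faster than the hindered secondary one and stop at the aldehyde.

Step 19
Reactants: 27 the hydroxy aldehyde from step 18
Product: 28 (1S)-1-(3-formyl-2-methoxy-4-{2-[(4-methoxybenzyl)oxy]-4-methyl-6-[(1E)-3-oxobut-1-en-1-yl]phenoxy}phenyl)-3-methylbutyl acetate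
Conditions: Ac2O, Et3N, DMAP (cat.), CH2Cl2, 0 °C → rt
Reagents that add atoms: acetic anhydride, CC(=O)OC(C)=O
Why: DMAP-catalysed O-acylation of the secondary alcohol occurs at oxygen, so the (S) configuration is retained.

Step 20
Reactants: 28 the acetoxy aldehyde from step 19
Product: 29 3-[(1S)-1-(acetyloxy)-3-methylbutyl]-2-methoxy-6-{2-[(4-methoxybenzyl)oxy]-4-methyl-6-[(1E)-3-oxobut-1-en-1-yl]phenoxy}benzoic acid
Conditions: NaClO2, NaH2PO4, 2-methylbut-2-ene, t-BuOH/H2O, rt
Reagents that add atoms: sodium chlorite, [Na+].[O-]Cl=O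
Why: Pinnick oxidation converts the hindered aryl aldehyde into the acid without touching enone, acetate or PMB ether, the alkene additive trapping HOCl.

Step 21
Reactants: 29 the PMB-protected acid from step 20
Product: 30 3-[(1S)-1-(acetyloxy)-3-methylbutyl]-6-{2-hydroxy-4-methyl-6-[(1E)-3-oxobut-1-en-1-yl]phenoxy}-2-methoxybenzoic acid (CNP0281268.1)
Conditions: DDQ, CH2Cl2/H2O (18:1), 0 °C → rt
Reagents that add atoms: none
Why: Oxidative PMB ether cleavage (hydride abstraction by DDQ, then hydrolysis of the oxocarbenium ion) is neutral, so the acid-labile benzylic acetate, the enone and the methyl ether should survive.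

Compound list
1 | L-leucine, (S)-2-amino-4-methylpentanoic acid | CC(C)C[C@H](N)C(=O)O | starting material
2 | (S)-2-hydroxy-4-methylpentanoic acid | CC(C)C[C@H](O)C(=O)O | intermediate
3 | methyl (S)-2-hydroxy-4-methylpentanoate | CC(C)C[C@H](O)C(=O)OC | intermediate
4 | methyl (S)-2-[(tert-butyldimethylsilyl)oxy]-4-methylpentanoate | CC(C)C[C@H](O[Si](C)(C)C(C)(C)C)C(=O)OC | intermediate
5 | (S)-2-[(tert-butyldimethylsilyl)oxy]-4-methylpentanal | CC(C)C[C@H](O[Si](C)(C)C(C)(C)C)C=O | intermediate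
6 | (3E,5S)-5-[(tert-butyldimethylsilyl)oxy]-7-methyloct-3-en-2-one | CC(C)C[C@H](O[Si](C)(C)C(C)(C)C)/C=C/C(C)=O | intermediate
7 | (5E,7S)-7-[(tert-butyldimethylsilyl)oxy]-1,1,1-trifluoro-9-methyldec-5-ene-2,4-dione (crude, not purified) | CC(C)C[C@H](O[Si](C)(C)C(C)(C)C)/C=C/C(=O)CC(=O)C(F)(F)F | intermediate
8 | (3E,5S)-5-[(tert-butyldimethylsilyl)oxy]-1-diazo-7-methyloct-3-en-2-one | CC(C)C[C@H](O[Si](C)(C)C(C)(C)C)/C=C/C(=O)C=[N+]=[N-] | intermediate
9 | 2-methoxy-4-methylphenol | COc1cc(C)ccc1O | starting material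
10 | 2-hydroxy-3-methoxy-5-methylbenzaldehyde | COc1cc(C)cc(C=O)c1O | intermediate
11 | 2,3-dihydroxy-5-methylbenzaldehyde | Oc1cc(C)cc(C=O)c1O | intermediate
12 | 2-hydroxy-3-[(4-methoxybenzyl)oxy]-5-methylbenzaldehyde | COc1ccc(COc2cc(C)cc(C=O)c2O)cc1 | intermediate
13 | 2-(1,3-dioxolan-2-yl)-6-[(4-methoxybenzyl)oxy]-4-methylphenol | COc1ccc(COc2cc(C)cc(C3OCCO3)c2O)cc1 | intermediate
14 | trichloroethene | ClC=C(Cl)Cl | starting material
15 | 2-{2-[(E)-1,2-dichloroethenoxy]-3-[(4-methoxybenzyl)oxy]-5-methylphenyl}-1,3-dioxolane | COc1ccc(COc2cc(C)cc(C3OCCO3)c2O/C(Cl)=C\Cl)cc1 | intermediate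
16 | lithium {2-(1,3-dioxolan-2-yl)-6-[(4-methoxybenzyl)oxy]-4-methylphenoxy}acetylide (not isolated) | [Li]C#COc1c(OCc2ccc(OC)cc2)cc(C)cc1C1OCCO1 | intermediate
17 | 3-{2-(1,3-dioxolan-2-yl)-6-[(4-methoxybenzyl)oxy]-4-methylphenoxy}prop-2-yn-1-ol | OCC#COc1c(OCc2ccc(OC)cc2)cc(C)cc1C1OCCO1 | intermediate
18 | tert-butyl[(3-{2-(1,3-dioxolan-2-yl)-6-[(4-methoxybenzyl)oxy]-4-methylphenoxy}prop-2-yn-1-yl)oxy]dimethylsilane | CC(C)(C)[Si](C)(C)OCC#COc1c(OCc2ccc(OC)cc2)cc(C)cc1C1OCCO1 | intermediate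
19 | (3E,5S)-5-[(tert-butyldimethylsilyl)oxy]-7-methylocta-1,3-dien-1-one, the vinylketene (not isolated) | CC(C)C[C@H](O[Si](C)(C)C(C)(C)C)/C=C/C=C=O | intermediate
20 | 4-[(1E,3S)-3-[(tert-butyldimethylsilyl)oxy]-5-methylhex-1-en-1-yl]-2-{[(tert-butyldimethylsilyl)oxy]methyl}-3-{2-(1,3-dioxolan-2-yl)-6-[(4-methoxybenzyl)oxy]-4-methylphenoxy}cyclobut-2-en-1-one, either configuration at C4 (not isolated) | CC(C)C[C@H](O[Si](C)(C)C(C)(C)C)/C=C/C1C(=O)C(CO[Si](C)(C)C(C)(C)C)=C1Oc1c(OCc2ccc(OC)cc2)cc(C)cc1C1OCCO1 | intermediate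
21 | (3E,5E,7S)-7-[(tert-butyldimethylsilyl)oxy]-2-{[(tert-butyldimethylsilyl)oxy]methyl}-3-{2-(1,3-dioxolan-2-yl)-6-[(4-methoxybenzyl)oxy]-4-methylphenoxy}-9-methyldeca-1,3,5-trien-1-one, the dienylketene with C2 and C5 cis on C3=C4 (not isolated) | O=C=C(CO[Si](C)(C)C(C)(C)C)/C(Oc1c(OCc2ccc(OC)cc2)cc(C)cc1C1OCCO1)=C\C=C\[C@H](CC(C)C)O[Si](C)(C)C(C)(C)C | intermediate
22 | 6-[(1S)-1-[(tert-butyldimethylsilyl)oxy]-3-methylbutyl]-2-{[(tert-butyldimethylsilyl)oxy]methyl}-3-{2-(1,3-dioxolan-2-yl)-6-[(4-methoxybenzyl)oxy]-4-methylphenoxy}cyclohexa-2,4-dien-1-one, either configuration at C6 (not isolated) | O=C1C(CO[Si](C)(C)C(C)(C)C)=C(Oc2c(OCc3ccc(OC)cc3)cc(C)cc2C2OCCO2)C=CC1[C@H](CC(C)C)O[Si](C)(C)C(C)(C)C | intermediate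
23 | 6-[(1S)-1-[(tert-butyldimethylsilyl)oxy]-3-methylbutyl]-2-{[(tert-butyldimethylsilyl)oxy]methyl}-3-{2-(1,3-dioxolan-2-yl)-6-[(4-methoxybenzyl)oxy]-4-methylphenoxy}phenol | Oc1c([C@H](CC(C)C)O[Si](C)(C)C(C)(C)C)ccc(Oc2c(OCc3ccc(OC)cc3)cc(C)cc2C2OCCO2)c1CO[Si](C)(C)C(C)(C)C | intermediate
24 | 2-{2-[2-{[(tert-butyldimethylsilyl)oxy]methyl}-4-[(1S)-1-[(tert-butyldimethylsilyl)oxy]-3-methylbutyl]-3-methoxyphenoxy]-3-[(4-methoxybenzyl)oxy]-5-methylphenyl}-1,3-dioxolane | COc1c([C@H](CC(C)C)O[Si](C)(C)C(C)(C)C)ccc(Oc2c(OCc3ccc(OC)cc3)cc(C)cc2C2OCCO2)c1CO[Si](C)(C)C(C)(C)C | intermediate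
25 | 2-{2-(hydroxymethyl)-4-[(1S)-1-hydroxy-3-methylbutyl]-3-methoxyphenoxy}-3-[(4-methoxybenzyl)oxy]-5-methylbenzaldehyde | COc1c([C@H](CC(C)C)O)ccc(Oc2c(OCc3ccc(OC)cc3)cc(C)cc2C=O)c1CO | intermediate
26 | (3E)-4-{2-[2-(hydroxymethyl)-4-[(1S)-1-hydroxy-3-methylbutyl]-3-methoxyphenoxy]-3-[(4-methoxybenzyl)oxy]-5-methylphenyl}but-3-en-2-one | COc1c([C@H](CC(C)C)O)ccc(Oc2c(OCc3ccc(OC)cc3)cc(C)cc2/C=C/C(C)=O)c1CO | intermediate
27 | 3-[(1S)-1-hydroxy-3-methylbutyl]-2-methoxy-6-{2-[(4-methoxybenzyl)oxy]-4-methyl-6-[(1E)-3-oxobut-1-en-1-yl]phenoxy}benzaldehyde | COc1c([C@H](CC(C)C)O)ccc(Oc2c(OCc3ccc(OC)cc3)cc(C)cc2/C=C/C(C)=O)c1C=O | intermediate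
28 | (1S)-1-(3-formyl-2-methoxy-4-{2-[(4-methoxybenzyl)oxy]-4-methyl-6-[(1E)-3-oxobut-1-en-1-yl]phenoxy}phenyl)-3-methylbutyl acetate | COc1c([C@H](CC(C)C)OC(C)=O)ccc(Oc2c(OCc3ccc(OC)cc3)cc(C)cc2/C=C/C(C)=O)c1C=O | intermediate
29 | 3-[(1S)-1-(acetyloxy)-3-methylbutyl]-2-methoxy-6-{2-[(4-methoxybenzyl)oxy]-4-methyl-6-[(1E)-3-oxobut-1-en-1-yl]phenoxy}benzoic acid | COc1c([C@H](CC(C)C)OC(C)=O)ccc(Oc2c(OCc3ccc(OC)cc3)cc(C)cc2/C=C/C(C)=O)c1C(=O)O | intermediate
30 | 3-[(1S)-1-(acetyloxy)-3-methylbutyl]-6-{2-hydroxy-4-methyl-6-[(1E)-3-oxobut-1-en-1-yl]phenoxy}-2-methoxybenzoic acid (CNP0281268.1) | COc1c([C@H](CC(C)C)OC(C)=O)ccc(Oc2c(O)cc(C)cc2/C=C/C(C)=O)c1C(=O)O | target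

Total step count: 21. Longest linear sequence: 15 steps (steps 7–13, 14, 15–21, from 2-methoxy-4-methylphenol); the leucine branch contributes steps 1–6.

Steps most likely to fail

Step 14. The aryloxy oxygen polarises the alkyne less than an alkoxy or siloxy oxygen, so the ketene–alkyne [2+2] may be slow and ketene dimerisation, acylation of the product phenol or photodegradation of the alkynyl ether may take over. The fallback sets out from 8, uses a siloxyalkyne as partner and attaches ring B afterwards by SNAr. Ethyl [(tert-butyldimethylsilyl)oxy]acetate is converted by Kowalski ynolate formation (CH2Br2, lithium 2,2,6,6-tetramethylpiperidide; n-BuLi) and O-silylation with i-Pr3SiCl into tert-butyldimethyl({3-[(triisopropylsilyl)oxy]prop-2-yn-1-yl}oxy)silane F1. Irradiation and heating of 8 with this alkyne, as in step 14, should give 6-[(1S)-1-[(tert-butyldimethylsilyl)oxy]-3-methylbutyl]-2-{[(tert-butyldimethylsilyl)oxy]methyl}-3-[(triisopropylsilyl)oxy]phenol F2. MeI and K2CO3 then give tert-butyl{(1S)-1-[3-{[(tert-butyldimethylsilyl)oxy]methyl}-2-methoxy-4-[(triisopropylsilyl)oxy]phenyl]-3-methylbutoxy}dimethylsilane F3, and KHF2 in MeOH cleaves only the aryl silyl ether to 4-[(1S)-1-[(tert-butyldimethylsilyl)oxy]-3-methylbutyl]-2-{[(tert-butyldimethylsilyl)oxy]methyl}-3-methoxyphenol F4. Separately, 2-fluoro-5-methylphenol is alkylated (PMBCl, K2CO3) to 1-fluoro-2-[(4-methoxybenzyl)oxy]-4-methylbenzene F5 and formylated next to fluorine (LiN(iPr)2, THF, −78 °C; DMF) to 2-fluoro-3-[(4-methoxybenzyl)oxy]-5-methylbenzaldehyde F6. SNAr of the phenoxide of the ring A phenol on this fluoride (K2CO3, DMF, 90 °C), activated by the ortho-formyl group, gives 2-{2-{[(tert-butyldimethylsilyl)oxy]methyl}-4-[(1S)-1-[(tert-butyldimethylsilyl)oxy]-3-methylbutyl]-3-methoxyphenoxy}-3-[(4-methoxybenzyl)oxy]-5-methylbenzaldehyde F7. Aqueous HF in MeCN removes both TBS groups, and the route is rejoined at 25.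

Step 12. Ring or benzylic lithiation may compete with the elimination, trapping by polymeric formaldehyde may be incomplete, and the free alkynyl ether carbinol may hydrate during isolation. The fallback sets out from 13 and avoids organolithium reagents and the free carbinol. [(tert-Butyldimethylsilyl)oxy]acetaldehyde is converted (CBr4, PPh3) into 1,1-dibromo-3-[(tert-butyldimethylsilyl)oxy]prop-1-ene F8. Copper-catalysed coupling of 13 with this dibromoalkene (CuI, 2,2'-bipyridine, K3PO4, toluene, 110 °C) should give 2-{2-({(1Z)-1-bromo-3-[(tert-butyldimethylsilyl)oxy]prop-1-en-1-yl}oxy)-3-[(4-methoxybenzyl)oxy]-5-methylphenyl}-1,3-dioxolane F9. KOtBu in THF eliminates HBr, and the route is rejoined at 18.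

Step 18. Chemoselectivity may be lost, with the secondary benzylic alcohol oxidised to the ketone alongside or after the primary one. The fallback sets out from 26 and replaces chemoselective oxidation by protecting-group differentiation. Selective silylation of the primary alcohol (TBSCl, imidazole, CH2Cl2, 0 °C) gives (3E)-4-{2-[2-{[(tert-butyldimethylsilyl)oxy]methyl}-4-[(1S)-1-hydroxy-3-methylbutyl]-3-methoxyphenoxy]-3-[(4-methoxybenzyl)oxy]-5-methylphenyl}but-3-en-2-one F10. Acetylation (Ac2O, DMAP) gives (1S)-1-(3-{[(tert-butyldimethylsilyl)oxy]methyl}-2-methoxy-4-{2-[(4-methoxybenzyl)oxy]-4-methyl-6-[(1E)-3-oxobut-1-en-1-yl]phenoxy}phenyl)-3-methylbutyl acetate F11. Desilylation (HF·pyridine, THF) gives (1S)-1-(3-(hydroxymethyl)-2-methoxy-4-{2-[(4-methoxybenzyl)oxy]-4-methyl-6-[(1E)-3-oxobut-1-en-1-yl]phenoxy}phenyl)-3-methylbutyl acetate F12. Dess–Martin oxidation of the primary alcohol then rejoins the route at 28.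

Further compounds
F1 | step 14 | tert-butyldimethyl({3-[(triisopropylsilyl)oxy]prop-2-yn-1-yl}oxy)silane | CC(C)[Si](OC#CCO[Si](C)(C)C(C)(C)C)(C(C)C)C(C)C
F2 | step 14 | 6-[(1S)-1-[(tert-butyldimethylsilyl)oxy]-3-methylbutyl]-2-{[(tert-butyldimethylsilyl)oxy]methyl}-3-[(triisopropylsilyl)oxy]phenol | Oc1c([C@H](CC(C)C)O[Si](C)(C)C(C)(C)C)ccc(O[Si](C(C)C)(C(C)C)C(C)C)c1CO[Si](C)(C)C(C)(C)C
F3 | step 14 | tert-butyl{(1S)-1-[3-{[(tert-butyldimethylsilyl)oxy]methyl}-2-methoxy-4-[(triisopropylsilyl)oxy]phenyl]-3-methylbutoxy}dimethylsilane | COc1c([C@H](CC(C)C)O[Si](C)(C)C(C)(C)C)ccc(O[Si](C(C)C)(C(C)C)C(C)C)c1CO[Si](C)(C)C(C)(C)C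
F4 | step 14 | 4-[(1S)-1-[(tert-butyldimethylsilyl)oxy]-3-methylbutyl]-2-{[(tert-butyldimethylsilyl)oxy]methyl}-3-methoxyphenol | COc1c([C@H](CC(C)C)O[Si](C)(C)C(C)(C)C)ccc(O)c1CO[Si](C)(C)C(C)(C)C
F5 | step 14 | 1-fluoro-2-[(4-methoxybenzyl)oxy]-4-methylbenzene | COc1ccc(COc2cc(C)ccc2F)cc1
F6 | step 14 | 2-fluoro-3-[(4-methoxybenzyl)oxy]-5-methylbenzaldehyde | COc1ccc(COc2cc(C)cc(C=O)c2F)cc1
F7 | step 14 | 2-{2-{[(tert-butyldimethylsilyl)oxy]methyl}-4-[(1S)-1-[(tert-butyldimethylsilyl)oxy]-3-methylbutyl]-3-methoxyphenoxy}-3-[(4-methoxybenzyl)oxy]-5-methylbenzaldehyde | COc1c([C@H](CC(C)C)O[Si](C)(C)C(C)(C)C)ccc(Oc2c(OCc3ccc(OC)cc3)cc(C)cc2C=O)c1CO[Si](C)(C)C(C)(C)C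
F8 | step 12 | 1,1-dibromo-3-[(tert-butyldimethylsilyl)oxy]prop-1-ene | BrC(Br)=CCO[Si](C)(C)C(C)(C)C
F9 | step 12 | 2-{2-({(1Z)-1-bromo-3-[(tert-butyldimethylsilyl)oxy]prop-1-en-1-yl}oxy)-3-[(4-methoxybenzyl)oxy]-5-methylphenyl}-1,3-dioxolane | COc1ccc(COc2cc(C)cc(C3OCCO3)c2O/C(Br)=C/CO[Si](C)(C)C(C)(C)C)cc1
F10 | step 18 | (3E)-4-{2-[2-{[(tert-butyldimethylsilyl)oxy]methyl}-4-[(1S)-1-hydroxy-3-methylbutyl]-3-methoxyphenoxy]-3-[(4-methoxybenzyl)oxy]-5-methylphenyl}but-3-en-2-one | COc1c([C@H](CC(C)C)O)ccc(Oc2c(OCc3ccc(OC)cc3)cc(C)cc2/C=C/C(C)=O)c1CO[Si](C)(C)C(C)(C)C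
F11 | step 18 | (1S)-1-(3-{[(tert-butyldimethylsilyl)oxy]methyl}-2-methoxy-4-{2-[(4-methoxybenzyl)oxy]-4-methyl-6-[(1E)-3-oxobut-1-en-1-yl]phenoxy}phenyl)-3-methylbutyl acetate | COc1c([C@H](CC(C)C)OC(C)=O)ccc(Oc2c(OCc3ccc(OC)cc3)cc(C)cc2/C=C/C(C)=O)c1CO[Si](C)(C)C(C)(C)C
F12 | step 18 | (1S)-1-(3-(hydroxymethyl)-2-methoxy-4-{2-[(4-methoxybenzyl)oxy]-4-methyl-6-[(1E)-3-oxobut-1-en-1-yl]phenoxy}phenyl)-3-methylbutyl acetate | COc1c([C@H](CC(C)C)OC(C)=O)ccc(Oc2c(OCc3ccc(OC)cc3)cc(C)cc2/C=C/C(C)=O)c1CO
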